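**Retrosynthetic overview**

1. Two Wittig disconnections (C11=C12 and C11'=C12') give commercial 2,7-dimethylocta-2,4,6-trienedial and two diastereomeric C15 phosphonium salts; both are 6S, one has the C5 hydroxyl cis to the side chain and the other trans.
2. Each salt comes from a C10 β-hydroxy aldehyde by HWE homologation with the commercial C5 phosphonocrotonate, ester reduction and bromide/PPh3 exchange.
3. Both aldehydes come from one bicyclic β-lactone. Reduction keeps its cis C5/C6 relation. For the trans series, ketal cleavage and β-elimination give the 6S enone acid, and epoxidation anti to the carboxylate followed by hydride opening puts the C5 hydroxyl on the other face.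
4. The β-lactone comes from an acyclic keto acid (3,3-dimethylglutaric anhydride + methallyl Grignard, ketalisation, ozonolysis) by a catalytic asymmetric aldol-lactonisation.
5. Ring order: the dioxolane first; then the cyclohexane and the oxetan-2-one close together in one operation; then the oxirane of the trans series. No ring is formed after the fragments are joined.

Assumption: (S)-HBTM is taken to give the β-lactone enantiomer drawn (otherwise (R)-HBTM is used), and the C3 carbinol centre made in the trans series is carried as an epimer mixture because it is oxidised away in the last step.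

Carotenoid numbering (C1–C7) is used for ring positions in the explanations.

**Route**

Step 1
Reactants: 1 3,3-dimethylglutaric anhydride; 2 2-methylallylmagnesium chloride
Product: 3 3,3,7-trimethyl-5-oxooct-7-enoic acid
Conditions: 2 (1.05 equiv) added slowly to 1, THF, −78 °C; dilute HCl work-up
Reagents that add atoms: none
Why: Acylation of the Grignard reagent by the cyclic anhydride (ring-opening addition); the magnesium carboxylate and the low temperature hold the reaction at the ketone stage, and no stereocentre is formed.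

Step 2
Reactants: 3 3,3,7-trimethyl-5-oxooct-7-enoic acid
Product: 4 3,3-dimethyl-4-[2-(2-methylprop-2-en-1-yl)-1,3-dioxolan-2-yl]butanoic acid
Conditions: Me3SiOCH2CH2OSiMe3 (2.5 equiv), Me3SiOSO2CF3 (5 mol%), CH2Cl2, −78 → −20 °C; pyridine, aqueous work-up at pH 4
Reagents that add atoms: 1,2-bis(trimethylsilyloxy)ethane, C[Si](C)(C)OCCO[Si](C)(C)C
Why: Noyori ketalisation masks the future C3 ketone under cold aprotic conditions in which the β,γ-alkene does not migrate; no stereocentre is formed.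

Step 3
Reactants: 4 3,3-dimethyl-4-[2-(2-methylprop-2-en-1-yl)-1,3-dioxolan-2-yl]butanoic acid
Product: 5 3,3-dimethyl-4-[2-(2-oxopropyl)-1,3-dioxolan-2-yl]butanoic acid
Conditions: O3, NaHCO3, CH2Cl2/MeOH, −78 °C; then Me2S, −78 → 23 °C
Reagents that add atoms: ozone, [O-][O+]=O
Why: Ozonolysis with reductive work-up turns the 1,1-disubstituted alkene into the methyl ketone while ketal and acid are inert; no stereocentre is formed.

Step 4
Reactants: 5 3,3-dimethyl-4-[2-(2-oxopropyl)-1,3-dioxolan-2-yl]butanoic acid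
Product: 7 (1S,6R)-2,2,6-trimethylspiro[7-oxabicyclo[4.2.0]octane-4,2'-[1,3]dioxolan]-8-one, via mixed tosyl anhydride 6 (not isolated)
Conditions: TsCl (1.25 equiv), (S)-2-phenyl-3,4-dihydro-2H-pyrimido[2,1-b][1,3]benzothiazole ((S)-HBTM, 20 mol%), iPr2NEt (4 equiv), LiCl (1 equiv), CH2Cl2, 23 °C, 5 added over 4 h
Reagents that add atoms: none
Why: Nucleophile-catalysed aldol-lactonisation (Romo NCAL): the mixed anhydride acylates the chiral isothiourea, the ammonium enolate adds to the methyl ketone and the aldolate expels the catalyst, so cyclohexane and oxetan-2-one close in the same operation; the cis ring fusion fixes C5–O cis to C7 and the catalyst sets the absolute sense (C5 R, C6 S).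

Step 5
Reactants: 7 (1S,6R)-2,2,6-trimethylspiro[7-oxabicyclo[4.2.0]octane-4,2'-[1,3]dioxolan]-8-one
Product: 8 (7R,8R)-8-(hydroxymethyl)-7,9,9-trimethyl-1,4-dioxaspiro[4.5]decan-7-ol
Conditions: LiBH4 (2 equiv), THF, 0 → 23 °C
Reagents that add atoms: none
Why: Hydride reduction of the strained lactone carbonyl (acyl C–O cleavage) gives the 1,3-diol with both stereocentres untouched.

Step 6
Reactants: 8 (7R,8R)-8-(hydroxymethyl)-7,9,9-trimethyl-1,4-dioxaspiro[4.5]decan-7-ol
Product: 9 (7R,8S)-7-hydroxy-7,9,9-trimethyl-1,4-dioxaspiro[4.5]decane-8-carbaldehyde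
Conditions: 2,2,6,6-tetramethylpiperidin-1-oxyl (TEMPO, 10 mol%), PhI(OAc)2 (1.1 equiv), CH2Cl2, 23 °C
Reagents that add atoms: none
Why: Oxoammonium oxidation is selective for the primary alcohol under neutral conditions, so the tertiary carbinol and the α-stereocentre of the aldehyde are preserved.

Step 7
Reactants: 9 (7R,8S)-7-hydroxy-7,9,9-trimethyl-1,4-dioxaspiro[4.5]decane-8-carbaldehyde; 10 triethyl 3-methyl-4-phosphonocrotonate
Product: 11 ethyl (2E,4E)-5-[(7R,8S)-7-hydroxy-7,9,9-trimethyl-1,4-dioxaspiro[4.5]decan-8-yl]-3-methylpenta-2,4-dienoate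
Conditions: 10 (2.2 equiv), LiN(SiMe3)2 (2.1 equiv), THF/DMPU, −78 °C; then 9, −78 → −30 °C
Reagents that add atoms: none
Why: Horner–Wadsworth–Emmons olefination with the preformed vinylogous phosphonate anion forms the 7E alkene (9E comes from the reagent) at temperatures where the lithium aldolate neither undergoes retro-aldol cleavage nor epimerises at C6.

Step 8
Reactants: 11 ethyl (2E,4E)-5-[(7R,8S)-7-hydroxy-7,9,9-trimethyl-1,4-dioxaspiro[4.5]decan-8-yl]-3-methylpenta-2,4-dienoate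
Product: 12 (2E,4E)-5-[(7R,8S)-7-hydroxy-7,9,9-trimethyl-1,4-dioxaspiro[4.5]decan-8-yl]-3-methylpenta-2,4-dien-1-ol
Conditions: iBu2AlH (3.5 equiv), CH2Cl2, −78 °C; aq. KNaC4H4O6
Reagents that add atoms: none
Why: 1,2-Reduction of the dienoate by iBu2AlH gives the primary allylic alcohol without touching ketal, alkenes or stereocentres.

Step 9
Reactants: 12 (2E,4E)-5-[(7R,8S)-7-hydroxy-7,9,9-trimethyl-1,4-dioxaspiro[4.5]decan-8-yl]-3-methylpenta-2,4-dien-1-ol
Product: 14 {(2E,4E)-5-[(7R,8S)-7-hydroxy-7,9,9-trimethyl-1,4-dioxaspiro[4.5]decan-8-yl]-3-methylpenta-2,4-dien-1-yl}triphenylphosphonium bromide, via allylic bromide 13 (not isolated)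
Conditions: CBr4 (1.1 equiv), PPh3 (2.3 equiv), CH2Cl2, 0 → 23 °C
Reagents that add atoms: triphenylphosphine, c1ccc(cc1)P(c1ccccc1)c1ccccc1; carbon tetrabromide, BrC(Br)(Br)Br
Why: Appel bromination of the primary allylic alcohol followed in the same flask by SN2 quaternisation of the excess phosphine gives the Wittig salt under neutral conditions that spare ketal and tertiary alcohol.

Step 10
Reactants: 14 {(2E,4E)-5-[(7R,8S)-7-hydroxy-7,9,9-trimethyl-1,4-dioxaspiro[4.5]decan-8-yl]-3-methylpenta-2,4-dien-1-yl}triphenylphosphonium bromide; 15 (2E,4E,6E)-2,7-dimethylocta-2,4,6-trienedial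
Product: 16 (2E,4E,6E,8E,10E,12E)-13-[(7R,8S)-7-hydroxy-7,9,9-trimethyl-1,4-dioxaspiro[4.5]decan-8-yl]-2,7,11-trimethyltrideca-2,4,6,8,10,12-hexaenal
Conditions: 15 (3 equiv), NaOMe (1.1 equiv) added slowly, CH2Cl2/MeOH, −10 → 23 °C
Reagents that add atoms: none
Why: Wittig olefination of the semi-stabilised allylic ylide with an excess of the symmetrical dialdehyde gives the mono-condensation product; the new 11,12 bond forms as an E/Z mixture that is equilibrated in step 17.

Step 11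
Reactants: 7 (1S,6R)-2,2,6-trimethylspiro[7-oxabicyclo[4.2.0]octane-4,2'-[1,3]dioxolan]-8-one
Product: 19 (1R,2S,6R)-1,3,3-trimethyl-5-oxo-7-oxabicyclo[4.1.0]heptane-2-carboxylic acid, via keto β-lactone 17 (not isolated), via enone acid 18 (not isolated)
Conditions: 1 M HCl, THF, 23 °C; then Et3N, 23 °C; then 30% H2O2, NaOH, MeOH, 0 °C; acidify to pH 3 at 0 °C
Reagents that add atoms: water, O; hydrogen peroxide, OO
Why: Ketal hydrolysis unmasks the C3 ketone, enolisation ejects the β-carboxylate (E1cB opening of the β-lactone) to give the enone carboxylate with C6 intact, and Weitz–Scheffer epoxidation adds hydroperoxide to C5 on the face opposite the C6 carboxylate, so the C5 oxygen ends up trans to C7.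

Step 12
Reactants: 19 (1R,2S,6R)-1,3,3-trimethyl-5-oxo-7-oxabicyclo[4.1.0]heptane-2-carboxylic acid
Product: 20 (3S,4R)-4-(hydroxymethyl)-3,5,5-trimethylcyclohexane-1,3-diol (C1 epimer mixture)
Conditions: LiAlH4 (5 equiv), THF, 0 °C → reflux; Fieser work-up
Reagents that add atoms: none
Why: LiAlH4 reduces acid and ketone and opens the epoxide by hydride delivery to the less substituted C4 (2,3-epoxy alcohol to 1,3-diol), which leaves the C5–O bond and so the trans C5/C6 relation (5S,6R in carotenoid numbering) untouched.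

Step 13
Reactants: 20 (3S,4R)-4-(hydroxymethyl)-3,5,5-trimethylcyclohexane-1,3-diol
Product: 21 (1S,2S)-2,4-dihydroxy-2,6,6-trimethylcyclohexane-1-carbaldehyde (C4 epimer mixture)
Conditions: 2,2,6,6-tetramethylpiperidin-1-oxyl (TEMPO, 10 mol%), PhI(OAc)2 (1.1 equiv), CH2Cl2, 0 → 23 °C
Reagents that add atoms: none
Why: Oxoammonium oxidation takes the primary alcohol in preference to the hindered secondary and the tertiary alcohols, with no change at C5 or C6.

Step 14
Reactants: 21 (1S,2S)-2,4-dihydroxy-2,6,6-trimethylcyclohexane-1-carbaldehyde; 10 triethyl 3-methyl-4-phosphonocrotonate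
Product: 22 ethyl (2E,4E)-5-[(1S,2S)-2,4-dihydroxy-2,6,6-trimethylcyclohexyl]-3-methylpenta-2,4-dienoate
Conditions: 10 (3.3 equiv), LiN(SiMe3)2 (3.2 equiv), THF/DMPU, −78 °C; then 21, −78 → −30 °C
Reagents that add atoms: none
Why: Horner–Wadsworth–Emmons olefination as in step 7, with extra anion to cover the two hydroxyl groups, gives the 7E diene ester without touching C5 or C6.

Step 15
Reactants: 22 ethyl (2E,4E)-5-[(1S,2S)-2,4-dihydroxy-2,6,6-trimethylcyclohexyl]-3-methylpenta-2,4-dienoate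
Product: 23 (2E,4E)-5-[(1S,2S)-2,4-dihydroxy-2,6,6-trimethylcyclohexyl]-3-methylpenta-2,4-dien-1-ol
Conditions: iBu2AlH (4.5 equiv), CH2Cl2, −78 °C; aq. KNaC4H4O6
Reagents that add atoms: none
Why: 1,2-Reduction of the dienoate by iBu2AlH to the allylic alcohol; stereocentres are not involved.

Step 16
Reactants: 23 (2E,4E)-5-[(1S,2S)-2,4-dihydroxy-2,6,6-trimethylcyclohexyl]-3-methylpenta-2,4-dien-1-ol
Product: 25 {(2E,4E)-5-[(1S,2S)-2,4-dihydroxy-2,6,6-trimethylcyclohexyl]-3-methylpenta-2,4-dien-1-yl}triphenylphosphonium bromide, via allylic bromide 24 (not isolated)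
Conditions: CBr4 (1.05 equiv), PPh3 (2.2 equiv), CH2Cl2, −20 → 23 °C
Reagents that add atoms: triphenylphosphine, c1ccc(cc1)P(c1ccccc1)c1ccccc1; carbon tetrabromide, BrC(Br)(Br)Br
Why: Appel bromination then phosphine quaternisation as in step 9; the primary allylic alcohol reacts far faster than the secondary and tertiary ring alcohols at this stoichiometry.

Step 17
Reactants: 16 (2E,4E,6E,8E,10E,12E)-13-[(7R,8S)-7-hydroxy-7,9,9-trimethyl-1,4-dioxaspiro[4.5]decan-8-yl]-2,7,11-trimethyltrideca-2,4,6,8,10,12-hexaenal; 25 {(2E,4E)-5-[(1S,2S)-2,4-dihydroxy-2,6,6-trimethylcyclohexyl]-3-methylpenta-2,4-dien-1-yl}triphenylphosphonium bromide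
Product: 26 (5S,6S,5'R,6'S)-3',3'-ethylenedioxy-5,6,5',6'-tetrahydro-β,β-carotene-3,5,5'-triol (all-E, C3 epimer mixture)
Conditions: NaOMe (1.2 equiv), CH2Cl2/MeOH, 0 → 23 °C; then I2 (2 mol%), CH2Cl2, daylight, 23 °C
Reagents that add atoms: none
Why: The second Wittig olefination joins the C25 and C15 halves, and iodine-catalysed photo-equilibration converts the 11Z, 11'Z and any 9Z isomers into the favoured all-E polyene; the ring stereocentres are not involved.

Step 18
Reactants: 26 (5S,6S,5'R,6'S)-3',3'-ethylenedioxy-5,6,5',6'-tetrahydro-β,β-carotene-3,5,5'-triol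
Product: 27 (5S,6S,5'R,6'S)-3,5,5'-trihydroxy-5,6,5',6'-tetrahydro-β,β-caroten-3'-one (all-E, C3 epimer mixture)
Conditions: 0.5 M HCl, THF/H2O, 0 → 23 °C, dark, argon
Reagents that add atoms: water, O
Why: Acid-catalysed hydrolysis of the dioxolane under conditions too mild to dehydrate the tertiary β-hydroxy ketone that it releases.

Step 19
Reactants: 27 (5S,6S,5'R,6'S)-3,5,5'-trihydroxy-5,6,5',6'-tetrahydro-β,β-caroten-3'-one
Product: 28 (5S,6S,5'R,6'S)-5,5'-dihydroxy-5,6,5',6'-tetrahydro-β,β-carotene-3,3'-dione (target)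
Conditions: Dess–Martin periodinane (1.5 equiv), pyridine (5 equiv), CH2Cl2, 0 °C, dark, argon
Reagents that add atoms: none
Why: Dess–Martin oxidation converts the secondary C3 carbinol (both epimers) into the ketone, while the tertiary alcohols and the polyene are unaffected and the buffer prevents β-elimination.

**Compound list**

1 | 3,3-dimethylglutaric anhydride (4,4-dimethyloxane-2,6-dione) | CC1(C)CC(=O)OC(=O)C1 | starting material
2 | 2-methylallylmagnesium chloride | CC(=C)C[Mg]Cl | starting material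
3 | 3,3,7-trimethyl-5-oxooct-7-enoic acid | CC(=C)CC(=O)CC(C)(C)CC(=O)O | intermediate
4 | 3,3-dimethyl-4-[2-(2-methylprop-2-en-1-yl)-1,3-dioxolan-2-yl]butanoic acid | CC(=C)CC1(CC(C)(C)CC(=O)O)OCCO1 | intermediate
5 | 3,3-dimethyl-4-[2-(2-oxopropyl)-1,3-dioxolan-2-yl]butanoic acid | CC(=O)CC1(CC(C)(C)CC(=O)O)OCCO1 | intermediate
6 | 3,3-dimethyl-4-[2-(2-oxopropyl)-1,3-dioxolan-2-yl]butanoic 4-methylbenzenesulfonic anhydride (mixed tosyl anhydride) | CC(=O)CC1(CC(C)(C)CC(=O)OS(=O)(=O)c2ccc(C)cc2)OCCO1 | intermediate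
7 | (1S,6R)-2,2,6-trimethylspiro[7-oxabicyclo[4.2.0]octane-4,2'-[1,3]dioxolan]-8-one (cis-fused β-lactone) | O=C1[C@H]2C(C)(C)CC3(OCCO3)C[C@@]2(C)O1 | intermediate
8 | (7R,8R)-8-(hydroxymethyl)-7,9,9-trimethyl-1,4-dioxaspiro[4.5]decan-7-ol (OH cis to CH2OH) | OC[C@H]1C(C)(C)CC2(OCCO2)C[C@@]1(C)O | intermediate
9 | (7R,8S)-7-hydroxy-7,9,9-trimethyl-1,4-dioxaspiro[4.5]decane-8-carbaldehyde | O=C[C@H]1C(C)(C)CC2(OCCO2)C[C@@]1(C)O | intermediate
10 | triethyl 3-methyl-4-phosphonocrotonate, ethyl (2E)-4-(diethoxyphosphoryl)-3-methylbut-2-enoate | CCOC(=O)/C=C(\C)CP(=O)(OCC)OCC | starting material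
11 | ethyl (2E,4E)-5-[(7R,8S)-7-hydroxy-7,9,9-trimethyl-1,4-dioxaspiro[4.5]decan-8-yl]-3-methylpenta-2,4-dienoate | CCOC(=O)/C=C(C)/C=C/[C@H]1C(C)(C)CC2(OCCO2)C[C@@]1(C)O | intermediate
12 | (2E,4E)-5-[(7R,8S)-7-hydroxy-7,9,9-trimethyl-1,4-dioxaspiro[4.5]decan-8-yl]-3-methylpenta-2,4-dien-1-ol | OC/C=C(C)/C=C/[C@H]1C(C)(C)CC2(OCCO2)C[C@@]1(C)O | intermediate
13 | (7R,8S)-8-[(1E,3E)-5-bromo-3-methylpenta-1,3-dien-1-yl]-7,9,9-trimethyl-1,4-dioxaspiro[4.5]decan-7-ol | BrC/C=C(C)/C=C/[C@H]1C(C)(C)CC2(OCCO2)C[C@@]1(C)O | intermediate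
14 | {(2E,4E)-5-[(7R,8S)-7-hydroxy-7,9,9-trimethyl-1,4-dioxaspiro[4.5]decan-8-yl]-3-methylpenta-2,4-dien-1-yl}triphenylphosphonium bromide | C(/C=C(C)/C=C/[C@H]1C(C)(C)CC2(OCCO2)C[C@@]1(C)O)[P+](c1ccccc1)(c1ccccc1)c1ccccc1.[Br-] | intermediate
15 | (2E,4E,6E)-2,7-dimethylocta-2,4,6-trienedial | O=C/C(C)=C/C=C/C=C(C)/C=O | starting material
16 | (2E,4E,6E,8E,10E,12E)-13-[(7R,8S)-7-hydroxy-7,9,9-trimethyl-1,4-dioxaspiro[4.5]decan-8-yl]-2,7,11-trimethyltrideca-2,4,6,8,10,12-hexaenal | O=C/C(C)=C/C=C/C=C(C)/C=C/C=C(C)/C=C/[C@H]1C(C)(C)CC2(OCCO2)C[C@@]1(C)O | intermediate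
17 | (1S,6R)-2,2,6-trimethyl-7-oxabicyclo[4.2.0]octane-4,8-dione | O=C1[C@H]2C(C)(C)CC(=O)C[C@@]2(C)O1 | intermediate
18 | (1S)-2,6,6-trimethyl-4-oxocyclohex-2-ene-1-carboxylic acid | OC(=O)[C@H]1C(C)(C)CC(=O)C=C1C | intermediate
19 | (1R,2S,6R)-1,3,3-trimethyl-5-oxo-7-oxabicyclo[4.1.0]heptane-2-carboxylic acid (epoxide oxygen trans to CO2H) | OC(=O)[C@H]1C(C)(C)CC(=O)[C@@H]2O[C@]12C | intermediate
20 | (3S,4R)-4-(hydroxymethyl)-3,5,5-trimethylcyclohexane-1,3-diol (tertiary OH trans to CH2OH; C1 epimer mixture) | OC[C@H]1C(C)(C)CC(O)C[C@]1(C)O | intermediate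
21 | (1S,2S)-2,4-dihydroxy-2,6,6-trimethylcyclohexane-1-carbaldehyde (C4 epimer mixture) | O=C[C@H]1C(C)(C)CC(O)C[C@]1(C)O | intermediate
22 | ethyl (2E,4E)-5-[(1S,2S)-2,4-dihydroxy-2,6,6-trimethylcyclohexyl]-3-methylpenta-2,4-dienoate | CCOC(=O)/C=C(C)/C=C/[C@H]1C(C)(C)CC(O)C[C@]1(C)O | intermediate
23 | (2E,4E)-5-[(1S,2S)-2,4-dihydroxy-2,6,6-trimethylcyclohexyl]-3-methylpenta-2,4-dien-1-ol | OC/C=C(C)/C=C/[C@H]1C(C)(C)CC(O)C[C@]1(C)O | intermediate
24 | (3S,4S)-4-[(1E,3E)-5-bromo-3-methylpenta-1,3-dien-1-yl]-3,5,5-trimethylcyclohexane-1,3-diol | BrC/C=C(C)/C=C/[C@H]1C(C)(C)CC(O)C[C@]1(C)O | intermediate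
25 | {(2E,4E)-5-[(1S,2S)-2,4-dihydroxy-2,6,6-trimethylcyclohexyl]-3-methylpenta-2,4-dien-1-yl}triphenylphosphonium bromide | C(/C=C(C)/C=C/[C@H]1C(C)(C)CC(O)C[C@]1(C)O)[P+](c1ccccc1)(c1ccccc1)c1ccccc1.[Br-] | intermediate
26 | (5S,6S,5'R,6'S)-3',3'-ethylenedioxy-5,6,5',6'-tetrahydro-β,β-carotene-3,5,5'-triol (all-E, C3 epimer mixture) | CC(/C=C/C=C(C)/C=C/[C@H]1C(C)(C)CC(O)C[C@]1(C)O)=C\C=C\C=C(C)\C=C\C=C(C)\C=C\[C@H]1C(C)(C)CC2(OCCO2)C[C@@]1(C)O | intermediate
27 | (5S,6S,5'R,6'S)-3,5,5'-trihydroxy-5,6,5',6'-tetrahydro-β,β-caroten-3'-one (all-E, C3 epimer mixture) | CC(/C=C/C=C(C)/C=C/[C@H]1C(C)(C)CC(O)C[C@]1(C)O)=C\C=C\C=C(C)\C=C\C=C(C)\C=C\[C@H]1C(C)(C)CC(=O)C[C@@]1(C)O | intermediate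
28 | (5S,6S,5'R,6'S)-5,5'-dihydroxy-5,6,5',6'-tetrahydro-β,β-carotene-3,3'-dione (CNP0366900.1) | CC(/C=C/C=C(C)/C=C/[C@H]1C(C)(C)CC(=O)C[C@]1(C)O)=C\C=C\C=C(C)\C=C\C=C(C)\C=C\[C@H]1C(C)(C)CC(=O)C[C@@]1(C)O | target

**Step count and risks**

Total step count: 19.
Longest linear sequence: 13 steps (1–4, 11–16, 17–19; the branch 1–4, 5–10, 17–19 is equally long).

Steps most likely to fail:

Step 4. The aldol-lactonisation must close a six-membered ring from a neopentyl-type enolate carbon, and the sense and level of induction are untested on this substrate. Fallback, from 5 to 8: acylate lithiated 4-benzyl-1,3-oxazolidin-2-one (enantiomer giving (7R,8R)-8) with the pivaloyl mixed anhydride of 5 to give the N-acyl oxazolidinone F1. Close only the carbocycle by a magnesium-halide-catalysed soft-enolisation aldol of the imide onto the methyl ketone (MgBr2·OEt2 cat., Et3N, Me3SiCl, EtOAc) to give the silylated aldol imide F2, with the auxiliary directing the face. LiBH4 reduction of the imide and K2CO3/MeOH desilylation then return diol 8.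

Step 7 (the same hazard applies in step 14). The β-hydroxy aldehyde can undergo retro-aldol cleavage or epimerise at C6 under the basic olefination. Fallback, from 8 to 11, reverses the polarity so that no β-hydroxy aldehyde is made: Mitsunobu thioetherification of the primary alcohol of 8 with 1-phenyl-1H-tetrazole-5-thiol (PPh3, diisopropyl azodicarboxylate) gives the tetrazolyl sulfide F3. Oxidation with (NH4)6Mo7O24·4H2O/H2O2 gives the tetrazolyl sulfone F4. Julia–Kocienski olefination (KN(SiMe3)2, 2.1 equiv, THF, −78 °C) with commercial ethyl (2E)-3-methyl-4-oxobut-2-enoate then gives ester 11 directly.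

Step 11. In the telescoped sequence the β-lactone may be saponified before it eliminates, C6 may erode in the enone, or the carboxylate may open the epoxide. Fallback, from 7 to 20: stop after the HCl and Et3N stages and isolate enone acid 18. Conjugate borylation of its sodium salt (CuCl, NaOtBu, 1,2-bis(diphenylphosphino)benzene, bis(pinacolato)diboron, MeOH, THF) adds boron to C5 anti to the carboxylate and gives the tertiary boronate F5. NaBO3·4H2O oxidation with retention gives the trans β-hydroxy keto acid F6, and LiAlH4 reduction of acid and ketone rejoins the route at triol 20.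

**Further compounds**

F1 | step 4 | 4-benzyl-3-{3,3-dimethyl-4-[2-(2-oxopropyl)-1,3-dioxolan-2-yl]butanoyl}-1,3-oxazolidin-2-one (the structures of F1 and F2 do not show the hand of the auxiliary) | CC(=O)CC1(CC(C)(C)CC(=O)N2C(Cc3ccccc3)COC2=O)OCCO1
F2 | step 4 | 4-benzyl-3-{[(7R,8S)-7,9,9-trimethyl-7-(trimethylsilyloxy)-1,4-dioxaspiro[4.5]decan-8-yl]carbonyl}-1,3-oxazolidin-2-one | O=C(N1C(Cc2ccccc2)COC1=O)[C@H]1C(C)(C)CC2(OCCO2)C[C@@]1(C)O[Si](C)(C)C
F3 | step 7 | 5-({[(7R,8S)-7-hydroxy-7,9,9-trimethyl-1,4-dioxaspiro[4.5]decan-8-yl]methyl}sulfanyl)-1-phenyl-1H-tetrazole | c1ccccc1-n1nnnc1SC[C@H]1C(C)(C)CC2(OCCO2)C[C@@]1(C)O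
F4 | step 7 | 5-({[(7R,8S)-7-hydroxy-7,9,9-trimethyl-1,4-dioxaspiro[4.5]decan-8-yl]methyl}sulfonyl)-1-phenyl-1H-tetrazole | c1ccccc1-n1nnnc1S(=O)(=O)C[C@H]1C(C)(C)CC2(OCCO2)C[C@@]1(C)O
F5 | step 11 | (1R,2R)-2,6,6-trimethyl-4-oxo-2-(4,4,5,5-tetramethyl-1,3,2-dioxaborolan-2-yl)cyclohexane-1-carboxylic acid (boryl trans to CO2H) | OC(=O)[C@H]1C(C)(C)CC(=O)C[C@]1(C)B1OC(C)(C)C(C)(C)O1
F6 | step 11 | (1S,2S)-2-hydroxy-2,6,6-trimethyl-4-oxocyclohexane-1-carboxylic acid (OH trans to CO2H) | OC(=O)[C@H]1C(C)(C)CC(=O)C[C@]1(C)O
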